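## Structural features

Ficucaricone C is an unsymmetrical benzil: a 1,2-dione whose two carbonyl carbons join C6 of a 2,2-dimethyl-2H-chromene to a para-(3-methylbut-2-enoxy)phenyl ring (ring B). Ring A of the chromene is substituted at five of its six carbons: OMe at C5, the dione at C6, a free OH at C7, the pyran oxygen at C8a and the pyran carbon C4 at C4a; only C8 carries hydrogen. The molecule is achiral and has no stereogenic double bond (the only disubstituted alkene, C3=C4, lies in the pyran ring), so no stereocentres stand next to each other and all control is regiochemical. The fragile groups are: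

- the 1,2-dione (hydroxide causes benzilic acid rearrangement, peroxide cleaves it, and the C7 hydroxyl can add to it);
- the electron-rich C3=C4 alkene of the chromene (acid, electrophilic oxidants);
- the aryl prenyl ether (acid, zerovalent palladium, strong heating);
- the free phenol.

The real difficulty is ring A: three oxygens in a 1,3,5-relation must end up as three different functions (methyl ether, free phenol, pyran ether), and two different carbon substituents must sit between defined pairs of them. A second difficulty is reaching the dione oxidation level in the presence of three alkenes. The key step uses the C5/C7/C8a oxygen pattern with C8–H: the C7 hydroxyl comes from a ketene carbonyl, the C5 methoxy from an ynol ether, and the C8a oxygen from a silyl enol ether inside a cyclobutenone. The carbon substituents at C4a and C6 travel in on cyclobutenone C2 and on the ynol ether β-carbon.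

## Logic of the disconnections

**25 ⇒ 23.** The O1–C2 bond of the pyran is cut and the C3=C4 unsaturation is removed, leaving a 3-methylbut-2-enyl chain on C4a next to a free C8a hydroxyl. The cut is made here because that chain is what the ring-forming step delivers at C4a, and C8a–OH is the only hydroxyl ortho to it, so only one chromene can form. The gain is that the pyran ring and its alkene shrink to a C5 side chain. The forward step needs an oxidant that removes hydride from the benzylic CH2 of ring A (passing through 24) without attacking the prenyl ether on ring B.

**23 ⇒ 22.** Two O–Si bonds are cut. Both phenols are carried as the same silyl ether so that one fluoride treatment frees them. The forward step must be buffered, because the 1,2-dione does not tolerate free base.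

**22 ⇒ 21.** Both carbonyl oxygens are removed and the dione is traced back to the C6–C≡C–ring B alkyne. The alkyne is linear, non-enolisable and heat-stable, and it is the form in which the two-carbon bridge can pass through a thermal ring synthesis. The forward oxidation must be specific for the triple bond in the presence of two trisubstituted alkenes.

**21 ⇒ 20.** The O–Si bond at C7 is cut. The C7 phenol must be masked before the alkyne is activated, because a free hydroxyl ortho to an alkyne cyclises to a benzofuran.

**20 ⇒ 7 + 15.** The C6–C7 and C4a–C5 bonds are cut; the C7–C8 bond is broken and re-formed during the forward reaction (through 16, 17, 18 and 19). Ring A dissolves into the four carbons of 7 (C7, C8, C8a, C4a) and two carbons of 15 (C5, C6). Atom mapping confirms the pattern: C7–OH from the carbonyl of 7, C8–H from its CH2, C8a–OSi from its silyl enol ether, C4a–prenyl from its C2, C5–OMe and C6–alkynyl from the ynol ether carbons of 15. All five substituents are therefore fixed by connectivity and the ring is made in one operation from two fragments of similar size. The forward step needs the methoxy-substituted triple bond of 15 to react in preference to the aryl-substituted one. Three design choices serve it: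

- 7 carries a bulky triisopropylsilyl group so that the vinylogous silyl ester neither hydrolyses nor hands silicon to the new phenol;
- 15 is a methyl (not ethyl) ynol ether, which has no β-hydrogen and cannot fragment on heating;
- 15 is used in excess so that the ketene is not consumed by acylating 20.

**7 ⇒ 6 ⇒ 5.** The O–Si bond and then the enol O–H are traced back to an O–ethyl vinylogous ester. 6 is the enol of a symmetrical 2-substituted cyclobutane-1,3-dione, so silylation can give only one constitution. The ethyl group of 5 could not be removed later beside the C5 methyl ether, which is why it is exchanged for silicon before ring A is built.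

**5 ⇒ 4.** The C1–C2 and C3–C4 bonds of the four-membered ring are cut, giving 4 and the parent ketene (a gaseous reagent). The polarity of the ynol ether puts the prenyl group on C2 and the oxygen on C3.

**4 ⇒ 1 + 2.** The C(sp)–C(sp3) bond is cut; this is alkylation of the acetylide 3. Displacement must take place at the primary carbon of 2, not at the dimethyl-substituted end.

**15 ⇒ 11 + 14.** The central C(sp)–C(sp) bond of the diyne is cut. An unsymmetrical diyne is best made from a 1-bromoalkyne and a terminal alkyne. The forward step needs cross-coupling to outrun homocoupling and needs the ynol ether to survive amine base.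

**14 ⇒ 12.** Two eliminations (methanol, then HCl) from a chloroacetal give the ynol ether through its salt 13.

**11 ⇒ 10 ⇒ 9 ⇒ 8 + 2.** In turn: HBr elimination, dibromo-olefination of an aldehyde, and an aryl ether O–C bond. All three are standard, and the last one introduces the ring B prenyl ether at the start.

## Other disconnections considered

**Alternative 1: aryne insertion into a carboxylic acid.**
- Cut: the C6–C(=O) bond and the C7–O bond.
- Forward key step: CsF unmasks the 6,7-aryne from silyl triflate A1. The carboxylate of acid A2 adds at C7, the aryl anion at C6 attacks the carbonyl, and the four-membered intermediate opens. The acyl group ends on C6 and the oxygen on C7, giving ketone A3. No ring closes.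
- In favour: the C5 methoxy directs the nucleophile to the distal aryne carbon, so the regiochemistry should be reliable. The chromene is present from the start, the C7 phenol appears unprotected, and ring B arrives as a simple acid.
- Against: A1 already contains the pentasubstituted ring A, so the hard part of the target is moved into the synthesis of A1, which needs C6/C8 discrimination on a 7-hydroxychromene. The acid can also protonate the aryl anion, which would give an aryl ester instead of the ketone. A3 is one oxidation level short, so the CH2 must still be oxidised beside the chromene alkene and a free phenol.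
- Comparison: on regiocontrol by polarity the two plans are equals. Alternative 1 is the better on the oxidation problem, since an enolisable ketone CH2 can be oxidised with base and oxygen, without a π-acid near the alkenes. It is also the better in needing no protecting group on ring A. The chosen plan is the better on structure: it builds ring A with all five substituents from acyclic pieces, and it is expected to be shorter once the steps to A1 are counted.

**Alternative 2: coumarin lactone as latent gem-dimethyl carbinol.**
- Cut: both C2–CH3 bonds (the O1–C2 bond is re-formed afterwards).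
- Forward key step: MeLi (two equivalents at the lactone carbonyl, plus one consumed by the phenoxide that is released) converts coumarin A4 into the Z-configured phenol tertiary alcohol A5. Acid then closes the pyran by dehydration.
- In favour: the Z geometry is inherited from the lactone ring, so ring closure is assured. Chromene formation is non-oxidative, and the methyl groups come from a cheap reagent.
- Against: it solves only the pyran ring. A4 presupposes ring A with its differentiated oxygens and a C6 alkyne, and alkynylation of a 5,7-dioxygenated coumarin meets the C6/C8 ambiguity. The alkyne still has to be oxidised, now with the acid- and oxidant-sensitive chromene alkene already present. The acid needed for ring closure also removes the methoxymethyl group and exposes a hydroxyl next to the alkyne.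
- Comparison: for pyran formation alone Alternative 2 is the equal of the chosen plan in reliability and the better in avoiding a quinone oxidant beside the prenyl ether. On mechanism it is a polar addition against a pericyclic cascade; both are well understood. On step economy the chosen plan is ahead: its pyran costs one step from a prenyl group that the ring synthesis installs for free, whereas the coumarin route adds lactone construction, addition and cyclodehydration to a ring A synthesis that must still be found.

**Alternative 3: propargyl ether hydroarylation with C8 blocked.**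
- Cut: the C4–C4a bond.
- Forward key step: PtCl4 (tetravalent platinum) activates the alkyne of the 1,1-dimethylpropargyl ether A6. C4a attacks the alkyne terminus in 6-endo fashion, closing the pyran to give A7. The iodine at C8 is removed afterwards to reach 25.
- In favour: the step is catalytic and redox-neutral, and the dione is in place before the ring closes, so no oxidation follows it.
- Against: C8 and C4a are both ortho to the ether oxygen and both activated, so the iodine is indispensable. It costs two extra steps, and its reductive removal must spare a reducible 1,2-dione, the chromene alkene and an allylic ether. PtCl4 is Lewis acidic and may ionise the prenyl ether or be bound by the chelating ortho-hydroxy dione. Ring A again has to be made by other means.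
- Comparison: as a pyran-forming step it is the equal of the quinone dehydrogenation in step count, and the better in needing no stoichiometric oxidant. On structure the chosen plan is the better because the prenyl group is placed on C4a by the ring synthesis itself, so no blocking group is needed. On step economy the blocking-group detour and the separate ring A synthesis put Alternative 3 behind.

Key step: step 10

Assumption: the target is treated as the open 1,2-dione (not its cyclic hemiketal) and is achiral; ketene is taken as a gas stream from an acetone-pyrolysis generator and is counted as a reagent.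

## Route

**Step 1**
Reactants: 1 ethoxyacetylene; 2 prenyl bromide (1-bromo-3-methylbut-2-ene)
Product: 4 1-ethoxy-5-methylhex-4-en-1-yne, via lithium ethoxyacetylide 3 (not isolated)
Conditions: n-BuLi, THF, −78 °C; then 2, DMPU, −78 °C → rt
Reagents that add atoms: none
Why: Deprotonation of the terminal ynol ether and SN2 alkylation of the acetylide at the primary allylic carbon (acetylide alkylation); the polar co-solvent loosens the lithium aggregate so that direct displacement should outrun SN2′ attack at the hindered dimethyl-substituted terminus.

**Step 2**
Reactants: 4 1-ethoxy-5-methylhex-4-en-1-yne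
Product: 5 3-ethoxy-2-(3-methylbut-2-enyl)cyclobut-2-en-1-one
Conditions: CH2=C=O (gas, from acetone pyrolysis), CH2Cl2, 0 °C → rt
Reagents that add atoms: ketene, C=C=O
Why: Ketene–ynol ether [2+2] cycloaddition: the nucleophilic β-carbon of 4 (the one bearing the prenyl group) bonds to the ketene carbonyl carbon and the ethoxy carbon to the ketene CH2, which places prenyl on C2 and ethoxy on C3. The unactivated trisubstituted alkene is far less nucleophilic and should not take part.

**Step 3**
Reactants: 5 3-ethoxy-2-(3-methylbut-2-enyl)cyclobut-2-en-1-one
Product: 6 3-hydroxy-2-(3-methylbut-2-enyl)cyclobut-2-en-1-one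
Conditions: 1 M HCl, THF, 0 °C → rt
Reagents that add atoms: water, O
Why: Acid hydrolysis of a vinylogous ester by addition–elimination at C3; dilute acid near room temperature is too weak to protonate the trisubstituted alkene. Acid is preferred to hydroxide, which would open the strained 1,3-dione by retro-Claisen cleavage.

**Step 4**
Reactants: 6 3-hydroxy-2-(3-methylbut-2-enyl)cyclobut-2-en-1-one
Product: 7 2-(3-methylbut-2-enyl)-3-(triisopropylsilyloxy)cyclobut-2-en-1-one
Conditions: TIPSCl, Et3N, CH2Cl2, 0 °C → rt
Reagents that add atoms: triisopropylsilyl chloride, CC(C)[Si](Cl)(C(C)C)C(C)C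
Why: O-Silylation of an acidic enol (a vinylogous acid), as in silyl ester formation; 6 is the enol of a symmetrical 1,3-dione, so either oxygen gives the same product. The bulky silyl group makes the vinylogous silyl ester robust to moisture and to heating.

**Step 5**
Reactants: 8 4-hydroxybenzaldehyde; 2 prenyl bromide
Product: 9 4-(3-methylbut-2-enoxy)benzaldehyde
Conditions: K2CO3, acetone, reflux
Reagents that add atoms: none
Why: Williamson etherification; the phenoxide of a para-formylphenol is a soft O-nucleophile that displaces the primary allylic bromide cleanly.

**Step 6**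
Reactants: 9 4-(3-methylbut-2-enoxy)benzaldehyde
Product: 10 1-(2,2-dibromoethenyl)-4-(3-methylbut-2-enoxy)benzene
Conditions: CBr4, PPh3, CH2Cl2, 0 °C
Reagents that add atoms: carbon tetrabromide, BrC(Br)(Br)Br
Why: Ramirez dibromo-olefination (first stage of the Corey–Fuchs sequence): the ylide formed from CBr4 and PPh3 undergoes a Wittig reaction with the aldehyde. No free bromine is present, so the prenyl double bond should not be attacked.

**Step 7**
Reactants: 10 1-(2,2-dibromoethenyl)-4-(3-methylbut-2-enoxy)benzene
Product: 11 1-(bromoethynyl)-4-(3-methylbut-2-enoxy)benzene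
Conditions: DBU, DMSO, 15 °C → rt
Reagents that add atoms: none
Why: E2 dehydrobromination of an aryl gem-dibromoalkene; an amidine base cannot perform halogen–metal exchange, so the reaction should stop at the 1-bromoalkyne.

**Step 8**
Reactants: 12 chloroacetaldehyde dimethyl acetal
Product: 14 methoxyacetylene, via sodium methoxyacetylide 13 (not isolated)
Conditions: NaNH2 (3 equiv), liq. NH3, −33 °C; then sat. aq. NH4Cl, −20 °C, distil into cold THF
Reagents that add atoms: none
Why: Two successive β-eliminations (methanol, then HCl) by amide base give the ynol ether, which is held as its sodium acetylide until a cold proton quench. The volatile product is distilled directly into cold THF and used as a solution.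

**Step 9**
Reactants: 11 1-(bromoethynyl)-4-(3-methylbut-2-enoxy)benzene; 14 methoxyacetylene
Product: 15 1-methoxy-4-[4-(3-methylbut-2-enoxy)phenyl]buta-1,3-diyne
Conditions: CuCl (cat.), NH2OH·HCl, n-BuNH2, THF–H2O, 0 °C
Reagents that add atoms: none
Why: Cadiot–Chodkiewicz coupling: the copper acetylide of 14 (monovalent copper kept reduced by hydroxylamine) couples with bromoalkyne 11 to give the unsymmetrical diyne. Ynol ethers are stable to cold aqueous amine base; 14 is used in excess and 11 is added slowly to suppress its homocoupling.

**Step 10**
Reactants: 7 2-(3-methylbut-2-enyl)-3-(triisopropylsilyloxy)cyclobut-2-en-1-one; 15 1-methoxy-4-[4-(3-methylbut-2-enoxy)phenyl]buta-1,3-diyne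
Product: 20 3-methoxy-4-(3-methylbut-2-enyl)-2-{[4-(3-methylbut-2-enoxy)phenyl]ethynyl}-5-(triisopropylsilyloxy)phenol, via vinylketene 16 (not isolated), via vinylcyclobutenone 17 (not isolated), via dienylketene 18 (not isolated), via cyclohexadienone 19 (not isolated)
Conditions: toluene (degassed), 15 (1.3 equiv), 80 → 110 °C, sealed tube
Reagents that add atoms: none
Why: Thermal conrotatory 4π opening of 7 breaks its C1–C4 bond and gives vinylketene 16; the β-carbon of the ynol ether in 15 attacks the ketene carbonyl carbon while the methoxy-bearing carbon bonds to the prenyl-bearing ketene carbon ([2+2]), giving 17. 17 opens again (4π) to dienylketene 18, which closes ring A as a six-membered carbocycle by thermal disrotatory 6π electrocyclisation between the ketene carbon and the terminal CH2, and enolisation of 19 gives phenol 20. The closest known reaction type is the Danheiser benzannulation of cyclobutenones with 1-alkoxyalkynes to resorcinol monoethers; both partners here are new members of their classes (a 3-silyloxycyclobutenone and a conjugated diynyl ether). Regiochemistry rests on the polarisation of the ynol ether (nucleophilic β-carbon, cation-stabilising methoxy on the α-carbon), so that C7 carries OH, C6 the arylethynyl group, C5 OMe, C4a the prenyl group and C8a the silyloxy group, with no other connectivity available. Chemoselectivity is needed for the methoxy-substituted triple bond over the aryl-substituted one and over the two prenyl alkenes; only the ynol ether is nucleophilic enough to add to a ketene without a catalyst at this temperature. No stereocentre survives: the quaternary carbon of 17 forms as a racemate and is destroyed in the next ring opening, and the unproductive geometry of 18 can return to 17 and re-open until the isomer able to cyclise is consumed. The methyl ynol ether has no β-hydrogen and cannot fragment by retro-ene reaction, the bulky silyl group should stay on its oxygen, and the excess of 15 keeps the ketene from acylating 20.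

**Step 11**
Reactants: 20 3-methoxy-4-(3-methylbut-2-enyl)-2-{[4-(3-methylbut-2-enoxy)phenyl]ethynyl}-5-(triisopropylsilyloxy)phenol
Product: 21 3-methoxy-4-(3-methylbut-2-enyl)-2-{[4-(3-methylbut-2-enoxy)phenyl]ethynyl}-1,5-bis(triisopropylsilyloxy)benzene
Conditions: TIPSCl, imidazole, DMF, rt
Reagents that add atoms: triisopropylsilyl chloride, CC(C)[Si](Cl)(C(C)C)C(C)C
Why: Standard silylation of an unhindered phenol; a free hydroxyl ortho to the alkyne would add to it (5-endo closure to a benzofuran) once the alkyne is activated by a metal. Using the same silyl group as at C8a allows one later deprotection.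

**Step 12**
Reactants: 21 3-methoxy-4-(3-methylbut-2-enyl)-2-{[4-(3-methylbut-2-enoxy)phenyl]ethynyl}-1,5-bis(triisopropylsilyloxy)benzene
Product: 22 1-[2-methoxy-3-(3-methylbut-2-enyl)-4,6-bis(triisopropylsilyloxy)phenyl]-2-[4-(3-methylbut-2-enoxy)phenyl]ethane-1,2-dione
Conditions: PdCl2 (10 mol %), DMSO, 120–140 °C
Reagents that add atoms: dimethyl sulfoxide, CS(C)=O
Why: Palladium-catalysed oxidation of a diarylalkyne to a benzil with DMSO as oxygen donor: divalent palladium activates the triple bond, the sulfoxide oxygen adds and dimethyl sulfide leaves, twice. Trisubstituted alkenes bind divalent palladium poorly and the solvent vastly outnumbers the flanking ether oxygens, so the prenyl groups and aryl ethers are expected to be spectators.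

**Step 13**
Reactants: 22 1-[2-methoxy-3-(3-methylbut-2-enyl)-4,6-bis(triisopropylsilyloxy)phenyl]-2-[4-(3-methylbut-2-enoxy)phenyl]ethane-1,2-dione
Product: 23 1-[4,6-dihydroxy-2-methoxy-3-(3-methylbut-2-enyl)phenyl]-2-[4-(3-methylbut-2-enoxy)phenyl]ethane-1,2-dione
Conditions: TBAF, AcOH, THF, 0 °C
Reagents that add atoms: none
Why: Fluoride cleavage of two aryl silyl ethers, both activated by the ortho or para carbonyl; acetic acid buffers the medium so that the 1,2-dione is not exposed to basic phenoxide or hydroxide (no benzilic acid rearrangement).

**Step 14**
Reactants: 23 1-[4,6-dihydroxy-2-methoxy-3-(3-methylbut-2-enyl)phenyl]-2-[4-(3-methylbut-2-enoxy)phenyl]ethane-1,2-dione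
Product: 25 ficucaricone C, 1-(7-hydroxy-5-methoxy-2,2-dimethyl-2H-chromen-6-yl)-2-[4-(3-methylbut-2-enoxy)phenyl]ethane-1,2-dione, via quinone methide 24 (not isolated)
Conditions: DDQ, toluene, 80 °C
Reagents that add atoms: none
Why: DDQ dehydrogenation of an ortho-prenylphenol: hydride abstraction from the benzylic CH2 of the electron-rich ring gives ortho-quinone methide 24, which closes the six-membered pyran (O1–C2 bond) by oxa-6π electrocyclisation. C8a–OH is the only hydroxyl ortho to the prenyl group, so a single chromene can form; the chelated C7–OH and the prenyl ether on the carbonyl-deactivated ring B are much poorer hydride donors.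

## Compound list

1 | ethoxyacetylene (ethoxyethyne) | CCOC#C | starting material
2 | prenyl bromide (1-bromo-3-methylbut-2-ene) | CC(C)=CCBr | starting material
3 | lithium ethoxyacetylide | [Li+].[C-]#COCC | intermediate (not isolated)
4 | 1-ethoxy-5-methylhex-4-en-1-yne | CCOC#CCC=C(C)C | intermediate
5 | 3-ethoxy-2-(3-methylbut-2-enyl)cyclobut-2-en-1-one | CCOC1=C(CC=C(C)C)C(=O)C1 | intermediate
6 | 3-hydroxy-2-(3-methylbut-2-enyl)cyclobut-2-en-1-one | OC1=C(CC=C(C)C)C(=O)C1 | intermediate
7 | 2-(3-methylbut-2-enyl)-3-(triisopropylsilyloxy)cyclobut-2-en-1-one | O=C1CC(O[Si](C(C)C)(C(C)C)C(C)C)=C1CC=C(C)C | intermediate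
8 | 4-hydroxybenzaldehyde | O=Cc1ccc(O)cc1 | starting material
9 | 4-(3-methylbut-2-enoxy)benzaldehyde | O=Cc1ccc(OCC=C(C)C)cc1 | intermediate
10 | 1-(2,2-dibromoethenyl)-4-(3-methylbut-2-enoxy)benzene | BrC(Br)=Cc1ccc(OCC=C(C)C)cc1 | intermediate
11 | 1-(bromoethynyl)-4-(3-methylbut-2-enoxy)benzene | BrC#Cc1ccc(OCC=C(C)C)cc1 | intermediate
12 | chloroacetaldehyde dimethyl acetal (2-chloro-1,1-dimethoxyethane) | COC(CCl)OC | starting material
13 | sodium methoxyacetylide | [Na+].[C-]#COC | intermediate (not isolated)
14 | methoxyacetylene (methoxyethyne) | COC#C | intermediate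
15 | 1-methoxy-4-[4-(3-methylbut-2-enoxy)phenyl]buta-1,3-diyne | COC#CC#Cc1ccc(OCC=C(C)C)cc1 | intermediate
16 | 2-(3-methylbut-2-enyl)-3-(triisopropylsilyloxy)buta-1,3-dien-1-one (vinylketene) | C=C(O[Si](C(C)C)(C(C)C)C(C)C)C(CC=C(C)C)=C=O | intermediate (not isolated)
17 | 3-methoxy-4-(3-methylbut-2-enyl)-2-{[4-(3-methylbut-2-enoxy)phenyl]ethynyl}-4-[1-(triisopropylsilyloxy)ethenyl]cyclobut-2-en-1-one (racemic, transient quaternary carbon) | O=C1C(C#Cc2ccc(OCC=C(C)C)cc2)=C(OC)C1(CC=C(C)C)C(=C)O[Si](C(C)C)(C(C)C)C(C)C | intermediate (not isolated)
18 | (3E)-3-methoxy-4-(3-methylbut-2-enyl)-2-{[4-(3-methylbut-2-enoxy)phenyl]ethynyl}-5-(triisopropylsilyloxy)hexa-1,3,5-trien-1-one (ketene carbon and silyloxyvinyl group cis across C3=C4) | O=C=C(C#Cc1ccc(OCC=C(C)C)cc1)/C(OC)=C(CC=C(C)C)\C(=C)O[Si](C(C)C)(C(C)C)C(C)C | intermediate (not isolated)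
19 | 3-methoxy-4-(3-methylbut-2-enyl)-2-{[4-(3-methylbut-2-enoxy)phenyl]ethynyl}-5-(triisopropylsilyloxy)cyclohexa-2,4-dien-1-one | O=C1CC(O[Si](C(C)C)(C(C)C)C(C)C)=C(CC=C(C)C)C(OC)=C1C#Cc1ccc(OCC=C(C)C)cc1 | intermediate (not isolated)
20 | 3-methoxy-4-(3-methylbut-2-enyl)-2-{[4-(3-methylbut-2-enoxy)phenyl]ethynyl}-5-(triisopropylsilyloxy)phenol | Oc1cc(O[Si](C(C)C)(C(C)C)C(C)C)c(CC=C(C)C)c(OC)c1C#Cc1ccc(OCC=C(C)C)cc1 | intermediate
21 | 3-methoxy-4-(3-methylbut-2-enyl)-2-{[4-(3-methylbut-2-enoxy)phenyl]ethynyl}-1,5-bis(triisopropylsilyloxy)benzene | CC(C)[Si](Oc1cc(O[Si](C(C)C)(C(C)C)C(C)C)c(CC=C(C)C)c(OC)c1C#Cc1ccc(OCC=C(C)C)cc1)(C(C)C)C(C)C | intermediate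
22 | 1-[2-methoxy-3-(3-methylbut-2-enyl)-4,6-bis(triisopropylsilyloxy)phenyl]-2-[4-(3-methylbut-2-enoxy)phenyl]ethane-1,2-dione | COc1c(CC=C(C)C)c(O[Si](C(C)C)(C(C)C)C(C)C)cc(O[Si](C(C)C)(C(C)C)C(C)C)c1C(=O)C(=O)c1ccc(OCC=C(C)C)cc1 | intermediate
23 | 1-[4,6-dihydroxy-2-methoxy-3-(3-methylbut-2-enyl)phenyl]-2-[4-(3-methylbut-2-enoxy)phenyl]ethane-1,2-dione | COc1c(CC=C(C)C)c(O)cc(O)c1C(=O)C(=O)c1ccc(OCC=C(C)C)cc1 | intermediate
24 | (6Z)-3-hydroxy-5-methoxy-6-(3-methylbut-2-enylidene)-4-{2-[4-(3-methylbut-2-enoxy)phenyl]-2-oxoacetyl}cyclohexa-2,4-dien-1-one (ortho-quinone methide, side chain syn to the ring carbonyl) | CC(C)=C/C=C1\C(=O)C=C(O)C(C(=O)C(=O)c2ccc(OCC=C(C)C)cc2)=C1OC | intermediate (not isolated)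
25 | ficucaricone C, 1-(7-hydroxy-5-methoxy-2,2-dimethyl-2H-chromen-6-yl)-2-[4-(3-methylbut-2-enoxy)phenyl]ethane-1,2-dione (achiral) | COc1c2c(cc(O)c1C(=O)C(=O)c1ccc(OCC=C(C)C)cc1)OC(C)(C)C=C2 | target

## Step count and least certain steps

Total: 14 steps. Longest linear sequence: 9 steps (steps 5, 6, 7, 9, 10, 11, 12, 13, 14; the branch through steps 1 to 4 and 10 to 14 is equally long).

**Step 10 (key step).** The most likely failure is a mismatch of rates. The push–pull cyclobutenone 7 may open only at a temperature at which the conjugated diynyl ether 15 oligomerises, and the second triple bond may lower the nucleophilicity of the ynol ether. Vinylketene 16 would then be lost to dimerisation and to acylation of the product phenol. The fallback exchanges the roles of the two partners, so that the ketenophile is a simple alkyl-substituted ynol ether and the arylethynyl group is a spectator on the cyclobutenone. It sets out from 13, 2 and 15 and returns at 21. Sodium acetylide 13 is alkylated in liquid ammonia with 2 to give 1-methoxy-5-methylhex-4-en-1-yne F1. Diyne 15 is combined with ketene as in step 2 (β-carbon to the ketene carbonyl) to give 3-methoxy-2-{[4-(3-methylbut-2-enoxy)phenyl]ethynyl}cyclobut-2-en-1-one F2. This is hydrolysed with dilute HCl to 3-hydroxy-2-{[4-(3-methylbut-2-enoxy)phenyl]ethynyl}cyclobut-2-en-1-one F3 and silylated (TIPSCl, Et3N) to 2-{[4-(3-methylbut-2-enoxy)phenyl]ethynyl}-3-(triisopropylsilyloxy)cyclobut-2-en-1-one F4. Heating F4 with F1 in toluene runs the same pericyclic cascade in the other orientation: the ketene carbonyl becomes C8a–OH, the prenyl-bearing β-carbon C4a, the methoxy carbon C5, the alkynyl-bearing carbon C6 and the silyloxy carbon C7. The product is 3-methoxy-2-(3-methylbut-2-enyl)-4-{[4-(3-methylbut-2-enoxy)phenyl]ethynyl}-5-(triisopropylsilyloxy)phenol F5. Silylation of F5 (TIPSCl, imidazole, DMF) gives 21.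

**Step 12 (alkyne to dione).** At 120–140 °C the ortho silyl ether may be lost, after which the oxygen would close onto the palladium-activated alkyne. Palladium hydride or acid traces may also isomerise or cleave the prenyl groups. The fallback replaces the one-step π-acid oxidation by a redox-neutral hydration followed by enolate autoxidation. It sets out from 21 and returns at 22. Hydration with Ph3PAuNTf2 (monovalent gold) in wet dioxane at moderate temperature gives 1-[2-methoxy-3-(3-methylbut-2-enyl)-4,6-bis(triisopropylsilyloxy)phenyl]-2-[4-(3-methylbut-2-enoxy)phenyl]ethan-1-one F6. This is drawn with the carbonyl next to the more electron-rich ring A, but either orientation of hydration converges in the next operation. Aerobic α-oxidation of the activated CH2 (DABCO, O2, DMF) gives 22; ground-state oxygen does not attack the trisubstituted alkenes.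

**Step 9 (Cadiot–Chodkiewicz coupling).** Likely problems are homocoupling of 11, loss of the volatile alkyne 14, and slow addition of the primary amine or water to the ynol ether. The fallback changes the bond-forming chemistry from a copper-mediated coupling of the free alkyne to a palladium cross-coupling of an isolable tin acetylide. It sets out from 13 and 11 and returns at 15. After the ammonia is evaporated, 13 is suspended in THF and quenched with Bu3SnCl to give tributyl(methoxyethynyl)stannane F7, a non-volatile liquid. Stille coupling of F7 with 11 [Pd(PPh3)4, zerovalent palladium, THF, 50 °C] gives 15 under anhydrous, amine-free conditions.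

**Step 14 (DDQ ring closure).** The quinone may also abstract hydride from the allylic O–CH2 of the ring B prenyl ether (oxidative loss of the ether), or the quinone methide may be trapped by the hydroquinone instead of cyclising. The fallback replaces dehydrogenation by selenoetherification and selenoxide elimination. It sets out from 23 and returns at 25. N-(Phenylselanyl)phthalimide with catalytic camphorsulfonic acid in CH2Cl2 should engage only the alkene that has an internal nucleophile. It closes the C8a oxygen onto the prenyl group to give racemic 1-[7-hydroxy-5-methoxy-2,2-dimethyl-3-(phenylselanyl)-3,4-dihydro-2H-chromen-6-yl]-2-[4-(3-methylbut-2-enoxy)phenyl]ethane-1,2-dione F8. Oxidation at selenium (NaIO4, aqueous THF, 0 °C) and syn-elimination of the selenoxide can remove hydrogen only from C4, because C2 is quaternary, and gives 25.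

**Step 2 (ketene cycloaddition).** Dimerisation of ketene may outrun its addition to 4, and gas-phase dosing is hard to control. The fallback uses a more electrophilic ketene made in the flask, followed by reductive removal of chlorine. It sets out from 4 and returns at 5. Dichloroketene (from trichloroacetyl chloride and Zn–Cu couple in ether) adds to 4 with the same regiochemistry to give 4,4-dichloro-3-ethoxy-2-(3-methylbut-2-enyl)cyclobut-2-en-1-one F9. Zinc in acetic acid with TMEDA removes both chlorines and gives 5.

## Further compounds

F1 | step 10 | 1-methoxy-5-methylhex-4-en-1-yne | COC#CCC=C(C)C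
F2 | step 10 | 3-methoxy-2-{[4-(3-methylbut-2-enoxy)phenyl]ethynyl}cyclobut-2-en-1-one | COC1=C(C#Cc2ccc(OCC=C(C)C)cc2)C(=O)C1
F3 | step 10 | 3-hydroxy-2-{[4-(3-methylbut-2-enoxy)phenyl]ethynyl}cyclobut-2-en-1-one | OC1=C(C#Cc2ccc(OCC=C(C)C)cc2)C(=O)C1
F4 | step 10 | 2-{[4-(3-methylbut-2-enoxy)phenyl]ethynyl}-3-(triisopropylsilyloxy)cyclobut-2-en-1-one | CC(C)[Si](OC1=C(C#Cc2ccc(OCC=C(C)C)cc2)C(=O)C1)(C(C)C)C(C)C
F5 | step 10 | 3-methoxy-2-(3-methylbut-2-enyl)-4-{[4-(3-methylbut-2-enoxy)phenyl]ethynyl}-5-(triisopropylsilyloxy)phenol | Oc1cc(O[Si](C(C)C)(C(C)C)C(C)C)c(C#Cc2ccc(OCC=C(C)C)cc2)c(OC)c1CC=C(C)C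
F6 | step 12 | 1-[2-methoxy-3-(3-methylbut-2-enyl)-4,6-bis(triisopropylsilyloxy)phenyl]-2-[4-(3-methylbut-2-enoxy)phenyl]ethan-1-one | COc1c(CC=C(C)C)c(O[Si](C(C)C)(C(C)C)C(C)C)cc(O[Si](C(C)C)(C(C)C)C(C)C)c1C(=O)Cc1ccc(OCC=C(C)C)cc1
F7 | step 9 | tributyl(methoxyethynyl)stannane | CCCC[Sn](CCCC)(CCCC)C#COC
F8 | step 14 | 1-[7-hydroxy-5-methoxy-2,2-dimethyl-3-(phenylselanyl)-3,4-dihydro-2H-chromen-6-yl]-2-[4-(3-methylbut-2-enoxy)phenyl]ethane-1,2-dione (racemic at C3) | COc1c2c(cc(O)c1C(=O)C(=O)c1ccc(OCC=C(C)C)cc1)OC(C)(C)C([Se]c1ccccc1)C2
F9 | step 2 | 4,4-dichloro-3-ethoxy-2-(3-methylbut-2-enyl)cyclobut-2-en-1-one | CCOC1=C(CC=C(C)C)C(=O)C1(Cl)Cl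
A1 | alternative 1 | 5-methoxy-2,2-dimethyl-6-(trimethylsilyl)-2H-chromen-7-yl trifluoromethanesulfonate | COc1c2c(cc(OS(=O)(=O)C(F)(F)F)c1[Si](C)(C)C)OC(C)(C)C=C2
A2 | alternative 1 | 2-[4-(3-methylbut-2-enoxy)phenyl]acetic acid | OC(=O)Cc1ccc(OCC=C(C)C)cc1
A3 | alternative 1 | 1-(7-hydroxy-5-methoxy-2,2-dimethyl-2H-chromen-6-yl)-2-[4-(3-methylbut-2-enoxy)phenyl]ethanone | COc1c2c(cc(O)c1C(=O)Cc1ccc(OCC=C(C)C)cc1)OC(C)(C)C=C2
A4 | alternative 2 | 5-methoxy-7-(methoxymethoxy)-6-{[4-(3-methylbut-2-enoxy)phenyl]ethynyl}-2H-chromen-2-one | COc1c2c(cc(OCOC)c1C#Cc1ccc(OCC=C(C)C)cc1)OC(=O)C=C2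
A5 | alternative 2 | 2-[(Z)-3-hydroxy-3-methylbut-1-enyl]-3-methoxy-5-(methoxymethoxy)-4-{[4-(3-methylbut-2-enoxy)phenyl]ethynyl}phenol | COc1c(/C=C\C(C)(C)O)c(O)cc(OCOC)c1C#Cc1ccc(OCC=C(C)C)cc1
A6 | alternative 3 | 1-[2-hydroxy-3-iodo-6-methoxy-4-(2-methylbut-3-yn-2-yloxy)phenyl]-2-[4-(3-methylbut-2-enoxy)phenyl]ethane-1,2-dione | COc1cc(OC(C)(C)C#C)c(I)c(O)c1C(=O)C(=O)c1ccc(OCC=C(C)C)cc1
A7 | alternative 3 | 1-(7-hydroxy-8-iodo-5-methoxy-2,2-dimethyl-2H-chromen-6-yl)-2-[4-(3-methylbut-2-enoxy)phenyl]ethane-1,2-dione | COc1c2c(c(I)c(O)c1C(=O)C(=O)c1ccc(OCC=C(C)C)cc1)OC(C)(C)C=C2
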